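**Strategy.** The target is cut at C4 of the upper flavan unit, a methine that carries two phloroglucinol-type rings: C4a of its own ring A and C6' of ring A of the lower gallocatechin. C4 is therefore treated as one aldehyde carbon that is arylated twice. Because the upper ring A is a symmetric 3,5-dioxygenated aryl ether with two equivalent ortho carbons, an open-chain (2R,3R)-3-aryloxy-2-benzyloxy-3-arylpropanal can close pyran ring C at C4–C4a and, in the same flask, be captured at C4 by C6' of an 8-bromo-protected gallocatechin. The precursor is built by Sharpless epoxidation and phenoxide opening; global hydrogenolysis finishes.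

Key step: step 11

Remarks on the chemistry:
- Unprimed locants refer to the upper flavan unit, primed locants (C2' to C8a') to the lower unit; the pyrogallol ring of each unit is called ring B.
- Aldehyde 13 is assumed not to be storable, so the lower unit is made first (steps 1–3) and step 10 is run directly before step 11.
- The CIP descriptor at C4 is S in bromide 15 and R in target 16 with unchanged geometry, because removal of the benzyl groups lowers the priority of C6' below that of C4a.

Step 1
Reactants: 1 (+)-gallocatechin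
Product: 2 (2R,3S)-5,7-bis(benzyloxy)-2-[3,4,5-tris(benzyloxy)phenyl]chroman-3-ol (penta-O-benzylgallocatechin)
Conditions: BnBr (5.5 equiv), K2CO3, DMF, −10 °C to rt, argon
Reagents that add atoms: benzyl bromide, BrCc1ccccc1
Why: Williamson etherification in which carbonate deprotonates only the five phenols and leaves the aliphatic 3-hydroxyl free, the weak base and exclusion of air protecting C2 from epimerisation and ring B from oxidation.

Step 2
Reactants: 2 penta-O-benzylgallocatechin
Product: 3 (2R,3S)-3,5,7-tris(benzyloxy)-2-[3,4,5-tris(benzyloxy)phenyl]chromane (hexa-O-benzylgallocatechin)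
Conditions: NaH (1.5 equiv), BnBr (1.3 equiv), Bu4NI (cat.), DMF, 0 °C to rt
Reagents that add atoms: benzyl bromide, BrCc1ccccc1
Why: Williamson etherification of the secondary alkoxide, safe with NaH because no free phenol remains to open ring C, so C2 and C3 are untouched.

Step 3
Reactants: 3 hexa-O-benzylgallocatechin
Product: 4 (2R,3S)-3,5,7-tris(benzyloxy)-8-bromo-2-[3,4,5-tris(benzyloxy)phenyl]chromane (8-bromo-hexa-O-benzylgallocatechin)
Conditions: NBS (1.0 equiv), CH2Cl2, −40 °C to 0 °C
Reagents that add atoms: N-bromosuccinimide, BrN1C(=O)CCC1=O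
Why: Electrophilic aromatic bromination should go to C8, the most nucleophilic and least hindered carbon of ring A (ortho to O1 and the 7-benzyloxy group, para to the 5-benzyloxy group), as is usual for benzylated flavan-3-ols, which leaves C6 as the only open position.

Step 4
Reactants: 5 3,4,5-tris(benzyloxy)benzaldehyde
Product: 6 ethyl (E)-3-[3,4,5-tris(benzyloxy)phenyl]prop-2-enoate
Conditions: (EtO)2P(O)CH2CO2Et, NaH, THF, 0 °C to rt
Reagents that add atoms: triethyl phosphonoacetate, CCOC(=O)CP(=O)(OCC)OCC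
Why: Horner–Wadsworth–Emmons olefination of an aromatic aldehyde with a stabilised phosphonate anion gives the E-enoate under thermodynamic control of the elimination.

Step 5
Reactants: 6 ethyl (E)-3-[3,4,5-tris(benzyloxy)phenyl]prop-2-enoate
Product: 7 (E)-3-[3,4,5-tris(benzyloxy)phenyl]prop-2-en-1-ol
Conditions: i-Bu2AlH (2.5 equiv), CH2Cl2, −78 °C to 0 °C
Reagents that add atoms: none
Why: i-Bu2AlH reduces the conjugated ester by 1,2-addition only, giving the allylic alcohol with the E double bond and the benzyl ethers intact.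

Step 6
Reactants: 7 (E)-3-[3,4,5-tris(benzyloxy)phenyl]prop-2-en-1-ol
Product: 8 [(2S,3S)-3-[3,4,5-tris(benzyloxy)phenyl]oxiran-2-yl]methanol
Conditions: Ti(OiPr)4 (10 mol %), L-(+)-diisopropyl tartrate (12 mol %), t-BuOOH (2 equiv, in decane), 4 Å molecular sieves, CH2Cl2, −20 °C
Reagents that add atoms: tert-butyl hydroperoxide, CC(C)(C)OO
Why: Sharpless asymmetric epoxidation, in which the titanium–L-(+)-tartrate catalyst delivers oxygen to the face of the E-allylic alcohol that gives the (2S,3S)-trans-epoxide, both new stereocentres being set by the catalyst, and the catalytic sieve conditions spare the acid-sensitive benzylic epoxide.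

Step 7
Reactants: 8 (2S,3S)-arylglycidol; 9 3,5-bis(benzyloxy)phenol
Product: 10 (2S,3R)-3-[3,5-bis(benzyloxy)phenoxy]-3-[3,4,5-tris(benzyloxy)phenyl]propane-1,2-diol
Conditions: 9 (1.5 equiv), NaOH (1.2 equiv), H2O/1,4-dioxane, 70 °C
Reagents that add atoms: none
Why: SN2 opening of a trans-3-arylglycidol by an aryloxide in aqueous base, known to occur at the benzylic C3 (activated by the aryl group, while C2 is deactivated by the adjacent C1 oxygen), inverts C3 from S to R and leaves C2 untouched, which gives the erythro pattern that becomes the 2,3-trans ring C.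

Step 8
Reactants: 10 (2S,3R)-diol
Product: 11 (4S)-4-{(R)-[3,5-bis(benzyloxy)phenoxy][3,4,5-tris(benzyloxy)phenyl]methyl}-2-phenyl-1,3-dioxolane (both epimers at the acetal carbon)
Conditions: PhCH(OMe)2 (1.5 equiv), pyridinium p-toluenesulfonate (cat.), 4 Å molecular sieves, CH2Cl2, rt
Reagents that add atoms: benzaldehyde dimethyl acetal, COC(OC)c1ccccc1
Why: Acid-catalysed transacetalisation of the 1,2-diol gives the five-membered benzylidene acetal, and the weak pyridinium acid is not expected to ionise the benzylic aryl ether.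

Step 9
Reactants: 11 benzylidene acetal
Product: 12 (2S,3R)-2-(benzyloxy)-3-[3,5-bis(benzyloxy)phenoxy]-3-[3,4,5-tris(benzyloxy)phenyl]propan-1-ol
Conditions: i-Bu2AlH (3 equiv), CH2Cl2, −78 °C to rt
Reagents that add atoms: none
Why: Regioselective reductive opening of a benzylidene acetal, in which aluminium binds the less hindered primary oxygen, that C–O bond breaks and hydride reduces the oxocarbenium ion, so the benzyl group stays on the secondary oxygen and both acetal epimers converge on one alcohol.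

Step 10
Reactants: 12 primary alcohol
Product: 13 (2R,3R)-2-(benzyloxy)-3-[3,5-bis(benzyloxy)phenoxy]-3-[3,4,5-tris(benzyloxy)phenyl]propanal
Conditions: Dess–Martin periodinane (1.3 equiv), CH2Cl2, 0 °C to rt; crude aldehyde used at once
Reagents that add atoms: none
Why: Dess–Martin oxidation is base-free and only weakly acidic, so the alpha stereocentre should not enolise and the beta aryloxy group should not be eliminated (the descriptor at C2 changes from S to R only through CIP priorities).

Step 11
Reactants: 13 (2R,3R)-aldehyde; 4 8-bromo-hexa-O-benzylgallocatechin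
Product: 15 dodeca-O-benzyl-8'-bromo derivative of the target, via flavan-4-ol 14 (not isolated)
Conditions: 4 (4 equiv), Sc(OTf)3 (0.2 equiv), CH2Cl2, −20 °C to rt, 13 added slowly
Reagents that add atoms: none
Why: Proposed new method: Sc(OTf)3 activates the aldehyde of 13 and one of the two equivalent ortho carbons of the tethered 3,5-bis(benzyloxy)phenyl ether attacks it in a 6-exo-trig Friedel–Crafts hydroxyalkylation that closes pyran ring C at C4–C4a and gives flavan-4-ol 14; the same acid then ionises the C4 hydroxyl of 14 to a cation delocalised over ring A and O1, which C6' of 4 captures to form the interflavan bond with loss of water. The closest known reactions are the acid-mediated double arylation of aldehydes by electron-rich arenes, the cyclisation of 3-aryloxypropanals to chroman-4-ols and the Lewis acid coupling of benzylated flavan-3,4-diols with flavan-3-ols, here merged in one flask. C2 and C3 come in with 13 and only C4 is new: the arene should add to the half-chair cation, whose C2 aryl group is pseudo-equatorial, from the face anti to the C3 benzyloxy group, giving the all-equatorial 2,3-trans-3,4-trans (4α) ring, which is also the more stable epimer. Site selectivity in the nucleophile is secured by the C8' bromine, which leaves C6' as the only unsubstituted carbon of its ring A. Self-condensation through C6 or C8 of the newly formed upper ring A is held back by the fourfold excess of 4 and the slow addition of 13, and if 4 attacks the aldehyde first, the diarylcarbinol so formed ionises and closes onto the tethered arene to the same methine.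

Step 12
Reactants: 15 dodeca-O-benzyl-8'-bromo dimer
Product: 16 target
Conditions: H2 (1 atm), Pd(OH)2/C, Et3N (1.2 equiv), THF/MeOH/H2O, rt
Reagents that add atoms: none
Why: Catalytic hydrogenolysis cleaves the twelve benzyl ethers and the aryl C–Br bond in one operation, the amine taking up HBr that could otherwise cleave the acid-labile interflavan bond, and no stereocentre is touched.

**Compound list**

1 | (+)-gallocatechin, (2R,3S)-2-(3,4,5-trihydroxyphenyl)chromane-3,5,7-triol | Oc1cc(O)c2c(c1)O[C@H](c1cc(O)c(O)c(O)c1)[C@@H](O)C2 | starting material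
2 | (2R,3S)-5,7-bis(benzyloxy)-2-[3,4,5-tris(benzyloxy)phenyl]chroman-3-ol | c3ccccc3COc1cc(OCc3ccccc3)c2c(c1)O[C@H](c1cc(OCc3ccccc3)c(OCc3ccccc3)c(OCc3ccccc3)c1)[C@@H](O)C2 | intermediate
3 | (2R,3S)-3,5,7-tris(benzyloxy)-2-[3,4,5-tris(benzyloxy)phenyl]chromane | c3ccccc3COc1cc(OCc3ccccc3)c2c(c1)O[C@H](c1cc(OCc3ccccc3)c(OCc3ccccc3)c(OCc3ccccc3)c1)[C@@H](OCc3ccccc3)C2 | intermediate
4 | (2R,3S)-3,5,7-tris(benzyloxy)-8-bromo-2-[3,4,5-tris(benzyloxy)phenyl]chromane | c3ccccc3COc1cc(OCc3ccccc3)c2c(c1Br)O[C@H](c1cc(OCc3ccccc3)c(OCc3ccccc3)c(OCc3ccccc3)c1)[C@@H](OCc3ccccc3)C2 | intermediate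
5 | 3,4,5-tris(benzyloxy)benzaldehyde | O=Cc1cc(OCc2ccccc2)c(OCc2ccccc2)c(OCc2ccccc2)c1 | starting material
6 | ethyl (E)-3-[3,4,5-tris(benzyloxy)phenyl]prop-2-enoate | CCOC(=O)/C=C/c1cc(OCc2ccccc2)c(OCc2ccccc2)c(OCc2ccccc2)c1 | intermediate
7 | (E)-3-[3,4,5-tris(benzyloxy)phenyl]prop-2-en-1-ol | OC/C=C/c1cc(OCc2ccccc2)c(OCc2ccccc2)c(OCc2ccccc2)c1 | intermediate
8 | [(2S,3S)-3-[3,4,5-tris(benzyloxy)phenyl]oxiran-2-yl]methanol | OC[C@@H]1O[C@H]1c1cc(OCc2ccccc2)c(OCc2ccccc2)c(OCc2ccccc2)c1 | intermediate
9 | 3,5-bis(benzyloxy)phenol | Oc1cc(OCc2ccccc2)cc(OCc2ccccc2)c1 | starting material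
10 | (2S,3R)-3-[3,5-bis(benzyloxy)phenoxy]-3-[3,4,5-tris(benzyloxy)phenyl]propane-1,2-diol | OC[C@H](O)[C@H](Oc1cc(OCc2ccccc2)cc(OCc2ccccc2)c1)c1cc(OCc2ccccc2)c(OCc2ccccc2)c(OCc2ccccc2)c1 | intermediate
11 | (4S)-4-{(R)-[3,5-bis(benzyloxy)phenoxy][3,4,5-tris(benzyloxy)phenyl]methyl}-2-phenyl-1,3-dioxolane, epimers at the acetal carbon | C1(c2ccccc2)OC[C@H](O1)[C@H](Oc1cc(OCc2ccccc2)cc(OCc2ccccc2)c1)c1cc(OCc2ccccc2)c(OCc2ccccc2)c(OCc2ccccc2)c1 | intermediate
12 | (2S,3R)-2-(benzyloxy)-3-[3,5-bis(benzyloxy)phenoxy]-3-[3,4,5-tris(benzyloxy)phenyl]propan-1-ol | OC[C@H](OCc1ccccc1)[C@H](Oc1cc(OCc2ccccc2)cc(OCc2ccccc2)c1)c1cc(OCc2ccccc2)c(OCc2ccccc2)c(OCc2ccccc2)c1 | intermediate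
13 | (2R,3R)-2-(benzyloxy)-3-[3,5-bis(benzyloxy)phenoxy]-3-[3,4,5-tris(benzyloxy)phenyl]propanal | O=C[C@H](OCc1ccccc1)[C@H](Oc1cc(OCc2ccccc2)cc(OCc2ccccc2)c1)c1cc(OCc2ccccc2)c(OCc2ccccc2)c(OCc2ccccc2)c1 | intermediate
14 | (2R,3S)-3,5,7-tris(benzyloxy)-2-[3,4,5-tris(benzyloxy)phenyl]chroman-4-ol, C4 epimers, not isolated | c3ccccc3COc1cc(OCc3ccccc3)c2c(c1)O[C@H](c1cc(OCc3ccccc3)c(OCc3ccccc3)c(OCc3ccccc3)c1)[C@@H](OCc3ccccc3)C2O | intermediate
15 | dodeca-O-benzyl-8'-bromo derivative of the target; upper unit 2R,3S,4S with ring C 2,3-trans-3,4-trans, lower unit 2R,3S | c3ccccc3COc1cc(OCc3ccccc3)c2c(c1)O[C@H](c1cc(OCc3ccccc3)c(OCc3ccccc3)c(OCc3ccccc3)c1)[C@@H](OCc3ccccc3)[C@@H]2c1c(OCc3ccccc3)c(Br)c2c(c1OCc3ccccc3)C[C@H](OCc3ccccc3)[C@@H](c1cc(OCc3ccccc3)c(OCc3ccccc3)c(OCc3ccccc3)c1)O2 | intermediate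
16 | target; upper unit 2R,3S,4R, lower unit 2R,3S | Oc1cc(O)c2c(c1)O[C@H](c1cc(O)c(O)c(O)c1)[C@@H](O)[C@@H]2c1c(O)cc2c(c1O)C[C@H](O)[C@@H](c1cc(O)c(O)c(O)c1)O2 | target

**Step count.** Total: 12 steps. Longest linear sequence: 9 steps (steps 4 to 12, from aldehyde 5).

**Steps most likely to fail**

1. Step 11 (carries the label). Three processes may intervene. The freshly formed upper ring A has free C6 and C8 and can compete with the hindered C6' of 4 for the C4 cation, leading to chain growth. The aldehyde may lose its aryloxy group by elimination or epimerise before it cyclises. Facial control at C4 may be incomplete. Fallback by known chemistry, setting out from 2: oxidation at C4 with DDQ in the presence of 2-ethoxyethanol (CH2Cl2, rt) should give the 4-(2-ethoxyethoxy)flavan-3-ol F1. Benzylation of its 3-hydroxyl (NaH, BnBr, DMF, 0 °C) should give the fully benzylated 4-(2-ethoxyethoxy)flavan F2. Condensation of this with excess 4 under catalytic TMSOTf (CH2Cl2, −78 °C), which is expected to be 3,4-trans-selective, returns to the route at 15. This drops the aldehyde and builds both halves from gallocatechin.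

2. Step 7. The epoxide opening may lose regio- and chemoselectivity in three ways: Payne rearrangement followed by attack at C1, C-alkylation by the ambident phloroglucinol-type phenoxide, or partial ionisation at the benzylic carbon that erodes the inversion. Fallback, setting out from 8: silylation of the primary hydroxyl (TBDPSCl, imidazole, DMF) should give the silyl glycidyl ether F3, which cannot rearrange. Opening with 9 and Cs2CO3 in DMF at 80 °C, where O-alkylation at the benzylic carbon is favoured, should give the secondary alcohol F4. Benzylation (NaH, BnBr, Bu4NI, THF, 0 °C) should give the benzyl silyl diether F5. Desilylation (TBAF, AcOH, THF) returns to the route at 12, bypassing steps 8 and 9.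

3. Step 9. The reductive cleavage may break the wrong acetal C–O bond, for instance if aluminium is directed by the neighbouring aryloxy oxygen, which would leave the benzyl group on the primary oxygen. Fallback, setting out from 10: tritylation of the primary hydroxyl (TrCl, Et3N, DMAP, CH2Cl2) should give the trityl ether F6. Benzylation of the secondary hydroxyl (NaH, BnBr, DMF, 0 °C), with no possibility of group migration, should give the benzyl trityl diether F7. Detritylation (p-TsOH cat., MeOH/CH2Cl2, rt) returns to the route at 12.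

**Further compounds**

F1 | step 11 | (2R,3S)-5,7-bis(benzyloxy)-4-(2-ethoxyethoxy)-2-[3,4,5-tris(benzyloxy)phenyl]chroman-3-ol, C4 epimers | c3ccccc3COc1cc(OCc3ccccc3)c2c(c1)O[C@H](c1cc(OCc3ccccc3)c(OCc3ccccc3)c(OCc3ccccc3)c1)[C@@H](O)C2OCCOCC
F2 | step 11 | (2R,3S)-3,5,7-tris(benzyloxy)-4-(2-ethoxyethoxy)-2-[3,4,5-tris(benzyloxy)phenyl]chromane, C4 epimers | c3ccccc3COc1cc(OCc3ccccc3)c2c(c1)O[C@H](c1cc(OCc3ccccc3)c(OCc3ccccc3)c(OCc3ccccc3)c1)[C@@H](OCc3ccccc3)C2OCCOCC
F3 | step 7 | tert-butyl{[(2S,3S)-3-[3,4,5-tris(benzyloxy)phenyl]oxiran-2-yl]methoxy}diphenylsilane | CC(C)(C)[Si](c1ccccc1)(c1ccccc1)OC[C@@H]1O[C@H]1c1cc(OCc2ccccc2)c(OCc2ccccc2)c(OCc2ccccc2)c1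
F4 | step 7 | (2S,3R)-3-[3,5-bis(benzyloxy)phenoxy]-1-[(tert-butyldiphenylsilyl)oxy]-3-[3,4,5-tris(benzyloxy)phenyl]propan-2-ol | CC(C)(C)[Si](c1ccccc1)(c1ccccc1)OC[C@H](O)[C@H](Oc1cc(OCc2ccccc2)cc(OCc2ccccc2)c1)c1cc(OCc2ccccc2)c(OCc2ccccc2)c(OCc2ccccc2)c1
F5 | step 7 | [(2S,3R)-2-(benzyloxy)-3-[3,5-bis(benzyloxy)phenoxy]-3-[3,4,5-tris(benzyloxy)phenyl]propoxy](tert-butyl)diphenylsilane | CC(C)(C)[Si](c1ccccc1)(c1ccccc1)OC[C@H](OCc1ccccc1)[C@H](Oc1cc(OCc2ccccc2)cc(OCc2ccccc2)c1)c1cc(OCc2ccccc2)c(OCc2ccccc2)c(OCc2ccccc2)c1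
F6 | step 9 | (2S,3R)-3-[3,5-bis(benzyloxy)phenoxy]-3-[3,4,5-tris(benzyloxy)phenyl]-1-(trityloxy)propan-2-ol | c1ccccc1C(c1ccccc1)(c1ccccc1)OC[C@H](O)[C@H](Oc1cc(OCc2ccccc2)cc(OCc2ccccc2)c1)c1cc(OCc2ccccc2)c(OCc2ccccc2)c(OCc2ccccc2)c1
F7 | step 9 | (2S,3R)-2-(benzyloxy)-3-[3,5-bis(benzyloxy)phenoxy]-3-[3,4,5-tris(benzyloxy)phenyl]propyl trityl ether | c1ccccc1C(c1ccccc1)(c1ccccc1)OC[C@H](OCc1ccccc1)[C@H](Oc1cc(OCc2ccccc2)cc(OCc2ccccc2)c1)c1cc(OCc2ccccc2)c(OCc2ccccc2)c(OCc2ccccc2)c1
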